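Cuts (flavan numbering): first the bond between the bridging CH2 on C8 and the one free ring carbon of the acylphloroglucinol ring, then the C4-C3 and O1-C2 bonds of ring C together in a retro oxa-[4+2] operation.
Enabling feature: C4 and the C8 methylene are both benzylic carbons of ring A ortho to a ring-A oxygen (O1 on C8a, OH on C7), so each can be the CH2 terminus of an ortho-quinone methide. A mirror-symmetric 4-O-benzyl-2,6-dihydroxybenzaldehyde carries the future bridge carbon as CHO, and its symmetry removes the C6/C8 choice.
Forward: rings A, B and the acylphloroglucinol ring are bought as arenes. Ring C is closed by cycloaddition of the ring-A quinone methide with an (E)-beta-acetoxystyrene carrying ring B. The C8 formyl group is then reduced, and the acylphloroglucinol captures a second quinone methide, which joins the halves without forming a ring.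
Stereochemistry: C2 and C3 arise together in the cycloaddition. They are trans from the E alkene (suprafacial addition, backed by acetoxonium participation) and (2R,3S) from a chiral phosphoric acid that selects the alkene face. Nothing later touches them.
The 3-acetate is removed before the base-sensitive methylene bridge exists, and hydrogenolysis of three benzyl ethers ends the route.
Key step: step 7

Assumption: no close analogue allows the sense of induction of the phosphoric acid to be predicted, so the route is written for the catalyst antipode that gives the (2R,3S) adduct.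

Step 1
Reactants: 1 2,4,6-trihydroxybenzaldehyde
Product: 2 4-(benzyloxy)-2,6-dihydroxybenzaldehyde
Conditions: BnBr (1.0 equiv), NaHCO3 (1.1 equiv), DMF, rt to 40 °C
Reagents that add atoms: benzyl bromide, BrCc1ccccc1
Why: Williamson etherification under weak base, in which hydrogen carbonate should ionise only the 4-hydroxyl (para to the formyl group and outside the hydrogen-bonded salicylaldehyde array), so that one benzyl group goes there and the mirror plane through C1 and C4 is kept.

Step 2
Reactants: 2 4-(benzyloxy)-2,6-dihydroxybenzaldehyde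
Product: 3 5-(benzyloxy)-7-hydroxy-2-phenyl-4H-1,3,2-benzodioxaborinine-8-carbaldehyde
Conditions: PhB(OH)2 (1.05 equiv), (CH2O)n (1.5 equiv), EtCO2H (cat.), toluene, reflux, Dean-Stark trap
Reagents that add atoms: paraformaldehyde (as formaldehyde), C=O; phenylboronic acid, OB(O)c1ccccc1
Why: Boronic-acid-templated ortho-hydroxymethylation of a phenol, in which the aryl boronate binds formaldehyde, delivers it through a cyclic transition state to the adjacent free carbon (C3 and C5 are equivalent) and traps the product as the dioxaborinine, so that no free salicyl alcohol meets hot acid and one equivalent of boronic acid limits the reaction to one side.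

Step 3
Reactants: 3 5-(benzyloxy)-7-hydroxy-2-phenyl-4H-1,3,2-benzodioxaborinine-8-carbaldehyde
Product: 4 4-(benzyloxy)-2,6-dihydroxy-3-(hydroxymethyl)benzaldehyde
Conditions: pinacol (1.2 equiv), THF, rt; boronate by-product washed out with hexane; 4 used promptly
Reagents that add atoms: none
Why: Boronate transesterification, in which pinacol forms the more stable five-membered phenylboronate and frees the salicyl alcohol under neutral, non-oxidising conditions, avoiding the Dakin oxidation of the salicylaldehyde that a peroxide cleavage would risk.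

Step 4
Reactants: 5 3,4-bis(benzyloxy)benzaldehyde
Product: 6 2-{(E)-2-[3,4-bis(benzyloxy)phenyl]ethenyl}-4,4,5,5-tetramethyl-1,3,2-dioxaborolane
Conditions: CH2(Bpin)2 (1.2 equiv), lithium 2,2,6,6-tetramethylpiperidide (1.2 equiv), THF, 0 °C; then 5, -78 °C to rt
Reagents that add atoms: bis(pinacolatoboryl)methane, CC1(C)OB(CB2OC(C)(C)C(C)(C)O2)OC1(C)C
Why: Boron-Wittig olefination, in which the lithiated gem-diboronate adds to the non-enolisable aldehyde and syn B-O elimination from the less crowded adduct should give the E alkenylboronate, fixing the alkene geometry that the key step relies on.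

Step 5
Reactants: 6 2-{(E)-2-[3,4-bis(benzyloxy)phenyl]ethenyl}-4,4,5,5-tetramethyl-1,3,2-dioxaborolane
Product: 7 potassium {(E)-2-[3,4-bis(benzyloxy)phenyl]ethenyl}trifluoroborate
Conditions: KHF2 (4 equiv, aq.), MeOH, rt
Reagents that add atoms: potassium hydrogen difluoride, [K+].[F-].F
Why: Standard conversion of a pinacol boronate into the crystalline trifluoroborate salt, which does not touch the alkene and allows purification of the E isomer by precipitation.

Step 6
Reactants: 7 potassium {(E)-2-[3,4-bis(benzyloxy)phenyl]ethenyl}trifluoroborate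
Product: 8 (E)-2-[3,4-bis(benzyloxy)phenyl]ethenyl acetate
Conditions: AcOH (2 equiv), CuBr (10 mol %), 4-(dimethylamino)pyridine (20 mol %), 4 Å MS, O2 (1 atm), MeCN, 60 °C
Reagents that add atoms: acetic acid, CC(=O)O
Why: Chan-Lam-type oxidative copper-catalysed C-O coupling of an alkenyltrifluoroborate with a carboxylic acid, which transfers the alkenyl group with retention and so carries the E geometry into the enol ester, whereas enol acetylation of the arylacetaldehyde would give E/Z mixtures.

Step 7
Reactants: 4 4-(benzyloxy)-2,6-dihydroxy-3-(hydroxymethyl)benzaldehyde; 8 (E)-2-[3,4-bis(benzyloxy)phenyl]ethenyl acetate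
Product: 10 (2R,3S)-3-acetoxy-5-(benzyloxy)-2-[3,4-bis(benzyloxy)phenyl]-7-hydroxychromane-8-carbaldehyde, via ortho-quinone methide 9 (not isolated)
Conditions: 3,3'-bis(2,4,6-triisopropylphenyl)-1,1'-binaphthyl-2,2'-diyl hydrogen phosphate (10 mol %, antipode giving the (2R,3S) adduct), 8 (1.5 equiv), 5 Å MS, CH2Cl2, 0 °C to rt, slow addition of 4
Reagents that add atoms: none
Why: Proposed new method: the phosphoric acid dehydrates 4 to the ortho-quinone methide 9 (CH2=C4a-C8a=O) and stays bound to its C8a carbonyl, C8 formyl and C7 hydroxyl oxygens, the acetoxy-bearing carbon of 8 adds to the exocyclic CH2 (C4-C3 bond) while positive charge builds up at the carbon benzylic to ring B, and the quinone methide oxygen collapses onto that carbon (O1-C2 bond). The closest known reactions are Brønsted acid catalysed inverse-electron-demand oxa-Diels-Alder reactions of in situ ortho-quinone methides with electron-rich styrenes and enecarbamates, chiral phosphoric acid versions included, and cycloadditions of formaldehyde-derived quinone methides of formylphloroglucinols with alkenes; untested is a beta-acyloxystyrene with a CH2-terminated quinone methide under enantiocontrol. Ring C closes as a six-membered ring in one intermolecular, strongly asynchronous [4+2] event, and if a discrete cation intervenes the second bond forms by 6-exo-trig capture of the para-benzyloxybenzyl cation by the C8a oxygen. C3 is fixed when the C4-C3 bond forms, by the enantiotopic face of the alkene that the catalyst pocket admits (C4 ends as a CH2 group, so the face of the quinone methide leaves no stereochemical trace), and C2 follows from C3 by suprafacial addition to the E alkene, a stepwise path leading to the same 2,3-trans product because the acetate bridges the cation as a trans-acetoxonium ion that O1 opens with inversion and because the product is diequatorial. The step needs regiocontrol, secured by acylation of the enol oxygen, which makes it a poor donor so that the para-benzyloxy group of ring B decides the polarisation of the alkene; closure through the right oxygen is secured by the benzyl ether on the other oxygen ortho to C4a, the C8 position of the formyl group by the mirror symmetry of 2, and self-condensation is held back by the formyl group and the slow addition.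

Step 8
Reactants: 10 (2R,3S)-3-acetoxy-5-(benzyloxy)-2-[3,4-bis(benzyloxy)phenyl]-7-hydroxychromane-8-carbaldehyde
Product: 11 (2R,3S)-5-(benzyloxy)-2-[3,4-bis(benzyloxy)phenyl]-3,7-dihydroxychromane-8-carbaldehyde
Conditions: K2CO3 (2 equiv), MeOH-THF, 0 °C to rt
Reagents that add atoms: none
Why: Carbonate-promoted transesterification with methanol removes the acetate while no methylene bridge is present (such bridges scramble in base by retro-Michael cleavage, the rottlerone change), and with the 4'-oxygen benzylated ring C cannot open to a quinone methide, so C2 should not epimerise.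

Step 9
Reactants: 11 (2R,3S)-5-(benzyloxy)-2-[3,4-bis(benzyloxy)phenyl]-3,7-dihydroxychromane-8-carbaldehyde
Product: 12 (2R,3S)-5-(benzyloxy)-2-[3,4-bis(benzyloxy)phenyl]-8-(hydroxymethyl)chromane-3,7-diol
Conditions: NaBH4 (1 equiv), THF-MeOH, -10 to 0 °C, short contact; pH 7 phosphate buffer; used without chromatography
Reagents that add atoms: none
Why: Borohydride reduction of the aryl aldehyde to the salicyl alcohol, kept cold and short so that the phenoxide does not expel the benzylic oxygen and take up a second hydride, with C2 and C3 untouched.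

Step 10
Reactants: 13 2,4,6-trihydroxytoluene
Product: 14 2-methyl-1-(2,4,6-trihydroxy-3-methylphenyl)propan-1-one
Conditions: i-PrCOCl (1.1 equiv), AlCl3 (4 equiv), CH2Cl2-MeNO2, 0 to 40 °C; aq. HCl work-up
Reagents that add atoms: isobutyryl chloride, CC(C)C(=O)Cl
Why: Friedel-Crafts acylation, in which the two free ring carbons of 13 are equivalent and the first acyl group deactivates the ring towards a second.

Step 11
Reactants: 14 2-methyl-1-(2,4,6-trihydroxy-3-methylphenyl)propan-1-one
Product: 15 1-[2-hydroxy-4,6-bis(methoxymethoxy)-3-methylphenyl]-2-methylpropan-1-one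
Conditions: MOMCl (2.2 equiv), i-Pr2NEt (2.5 equiv), CH2Cl2, 0 °C to rt
Reagents that add atoms: chloromethyl methyl ether, COCCl
Why: Selective MOM ether formation, in which the hydroxyl between the methyl and the acyl group is the most hindered one and is held in the hydrogen bond to the ketone, so that the two hydroxyls flanking the free ring carbon should react first, as is usual for 3-methylphloroacylphenones.

Step 12
Reactants: 15 1-[2-hydroxy-4,6-bis(methoxymethoxy)-3-methylphenyl]-2-methylpropan-1-one
Product: 16 1-[2-methoxy-4,6-bis(methoxymethoxy)-3-methylphenyl]-2-methylpropan-1-one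
Conditions: MeI (5 equiv), K2CO3 (3 equiv), DMF, 50 °C
Reagents that add atoms: iodomethane, CI
Why: Williamson O-methylation of the remaining chelated phenol, forced by excess iodomethane in a dipolar solvent, with a base too weak to enolise the isopropyl ketone and harmless to the MOM ethers.

Step 13
Reactants: 16 1-[2-methoxy-4,6-bis(methoxymethoxy)-3-methylphenyl]-2-methylpropan-1-one
Product: 17 1-(4,6-dihydroxy-2-methoxy-3-methylphenyl)-2-methylpropan-1-one
Conditions: 3 M HCl, MeOH, 55 °C
Reagents that add atoms: none
Why: Acid-catalysed acetal exchange with methanol cleaves both MOM ethers while the aryl methyl ether and the ketone are inert.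

Step 14
Reactants: 12 (2R,3S)-5-(benzyloxy)-2-[3,4-bis(benzyloxy)phenyl]-8-(hydroxymethyl)chromane-3,7-diol; 17 1-(4,6-dihydroxy-2-methoxy-3-methylphenyl)-2-methylpropan-1-one
Product: 19 1-[3-({(2R,3S)-5-(benzyloxy)-2-[3,4-bis(benzyloxy)phenyl]-3,7-dihydroxychroman-8-yl}methyl)-2,4-dihydroxy-6-methoxy-5-methylphenyl]-2-methylpropan-1-one, via flavan ortho-quinone methide 18 (not isolated)
Conditions: 17 (4 equiv), pyridinium p-toluenesulfonate (20 mol %), 4 Å MS, THF-CH2Cl2, rt, slow addition of 12
Reagents that add atoms: none
Why: Acid-triggered loss of water from the salicyl alcohol (C8-CH2OH ortho to the free C7-OH) gives quinone methide 18, and Michael-type Friedel-Crafts addition of the only free ring carbon of 17 followed by rearomatisation forms the bridge, the known way to unsymmetrical methylene-bridged acylphloroglucinols; 17 is the much stronger acid and should react through its phenolate in the pyridine-buffered medium, and its excess and the slow addition hold back attack by C6 of ring A.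

Step 15
Reactants: 19 1-[3-({(2R,3S)-5-(benzyloxy)-2-[3,4-bis(benzyloxy)phenyl]-3,7-dihydroxychroman-8-yl}methyl)-2,4-dihydroxy-6-methoxy-5-methylphenyl]-2-methylpropan-1-one
Product: 20 pilosanol B
Conditions: H2 (1 atm), 10% Pd/C, THF-MeOH, rt
Reagents that add atoms: none
Why: Catalytic hydrogenolysis of the three benzyl ethers under neutral conditions, as routinely applied to benzylated flavan-3-ols, under which the O1-C2 bond, the diarylmethane bridge and the hydrogen-bonded aryl ketone should survive and no stereocentre is affected.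

Compound list
1 | 2,4,6-trihydroxybenzaldehyde | O=Cc1c(O)cc(O)cc1O | starting material
2 | 4-(benzyloxy)-2,6-dihydroxybenzaldehyde | O=Cc1c(O)cc(OCc2ccccc2)cc1O | intermediate
3 | 5-(benzyloxy)-7-hydroxy-2-phenyl-4H-1,3,2-benzodioxaborinine-8-carbaldehyde | O=Cc1c(O)cc(OCc2ccccc2)c2c1OB(c1ccccc1)OC2 | intermediate
4 | 4-(benzyloxy)-2,6-dihydroxy-3-(hydroxymethyl)benzaldehyde | O=Cc1c(O)cc(OCc2ccccc2)c(CO)c1O | intermediate
5 | 3,4-bis(benzyloxy)benzaldehyde | O=Cc1ccc(OCc2ccccc2)c(OCc2ccccc2)c1 | starting material
6 | 2-{(E)-2-[3,4-bis(benzyloxy)phenyl]ethenyl}-4,4,5,5-tetramethyl-1,3,2-dioxaborolane | CC1(C)OB(/C=C/c2ccc(OCc3ccccc3)c(OCc3ccccc3)c2)OC1(C)C | intermediate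
7 | potassium {(E)-2-[3,4-bis(benzyloxy)phenyl]ethenyl}trifluoroborate | [K+].F[B-](F)(F)/C=C/c1ccc(OCc2ccccc2)c(OCc2ccccc2)c1 | intermediate
8 | (E)-2-[3,4-bis(benzyloxy)phenyl]ethenyl acetate | CC(=O)O/C=C/c1ccc(OCc2ccccc2)c(OCc2ccccc2)c1 | intermediate
9 | 4-(benzyloxy)-2-hydroxy-5-methylidene-6-oxocyclohexa-1,3-diene-1-carbaldehyde (ortho-quinone methide) | C=C1C(=O)C(C=O)=C(O)C=C1OCc1ccccc1 | intermediate
10 | (2R,3S)-3-acetoxy-5-(benzyloxy)-2-[3,4-bis(benzyloxy)phenyl]-7-hydroxychromane-8-carbaldehyde | O=Cc1c(O)cc(OCc2ccccc2)c2c1O[C@H](c1ccc(OCc3ccccc3)c(OCc3ccccc3)c1)[C@@H](OC(C)=O)C2 | intermediate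
11 | (2R,3S)-5-(benzyloxy)-2-[3,4-bis(benzyloxy)phenyl]-3,7-dihydroxychromane-8-carbaldehyde | O=Cc1c(O)cc(OCc2ccccc2)c2c1O[C@H](c1ccc(OCc3ccccc3)c(OCc3ccccc3)c1)[C@@H](O)C2 | intermediate
12 | (2R,3S)-5-(benzyloxy)-2-[3,4-bis(benzyloxy)phenyl]-8-(hydroxymethyl)chromane-3,7-diol | OCc1c(O)cc(OCc2ccccc2)c2c1O[C@H](c1ccc(OCc3ccccc3)c(OCc3ccccc3)c1)[C@@H](O)C2 | intermediate
13 | 2,4,6-trihydroxytoluene | Cc1c(O)cc(O)cc1O | starting material
14 | 2-methyl-1-(2,4,6-trihydroxy-3-methylphenyl)propan-1-one | CC(C)C(=O)c1c(O)cc(O)c(C)c1O | intermediate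
15 | 1-[2-hydroxy-4,6-bis(methoxymethoxy)-3-methylphenyl]-2-methylpropan-1-one | COCOc1cc(OCOC)c(C(=O)C(C)C)c(O)c1C | intermediate
16 | 1-[2-methoxy-4,6-bis(methoxymethoxy)-3-methylphenyl]-2-methylpropan-1-one | COCOc1cc(OCOC)c(C(=O)C(C)C)c(OC)c1C | intermediate
17 | 1-(4,6-dihydroxy-2-methoxy-3-methylphenyl)-2-methylpropan-1-one | COc1c(C)c(O)cc(O)c1C(=O)C(C)C | intermediate
18 | (2R,3S)-5-(benzyloxy)-2-[3,4-bis(benzyloxy)phenyl]-3-hydroxy-8-methylidene-3,4-dihydro-2H-chromen-7(8H)-one (ortho-quinone methide) | C=C1C(=O)C=C(OCc2ccccc2)C2=C1O[C@H](c1ccc(OCc3ccccc3)c(OCc3ccccc3)c1)[C@@H](O)C2 | intermediate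
19 | 1-[3-({(2R,3S)-5-(benzyloxy)-2-[3,4-bis(benzyloxy)phenyl]-3,7-dihydroxychroman-8-yl}methyl)-2,4-dihydroxy-6-methoxy-5-methylphenyl]-2-methylpropan-1-one | COc1c(C)c(O)c(Cc2c(O)cc(OCc3ccccc3)c3c2O[C@H](c2ccc(OCc4ccccc4)c(OCc4ccccc4)c2)[C@@H](O)C3)c(O)c1C(=O)C(C)C | intermediate
20 | pilosanol B | COc1c(C)c(O)c(Cc2c(O)cc(O)c3c2O[C@H](c2ccc(O)c(O)c2)[C@@H](O)C3)c(O)c1C(=O)C(C)C | target

Total step count: 15.
Longest linear sequence: 8 steps (1, 2, 3, 7, 8, 9, 14, 15). The branch through steps 4, 5 and 6 is equally long, and the acylphloroglucinol branch (10 to 13, then 14 and 15) has 6 steps.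

Steps most likely to fail

Step 7. Enantiofacial discrimination may be insufficient, because the dienophile offers the phosphate no hydrogen-bond donor. An unselective background reaction through the free quinone methide, or through its para-quinone methide tautomer (the C7 hydroxyl is para to C4a), may also compete. The fallback gives up catalytic enantiocontrol and uses known chemistry only. It sets out from 4 and 8, which are combined under an achiral acid (diphenyl hydrogen phosphate, CH2Cl2) in the known acid-promoted quinone methide/styrene hetero-Diels-Alder reaction. This should give the racemic trans adduct, that is 10 together with its mirror image (2S,3R)-3-acetoxy-5-(benzyloxy)-2-[3,4-bis(benzyloxy)phenyl]-7-hydroxychromane-8-carbaldehyde F1. A lipase-catalysed kinetic resolution follows (Candida antarctica lipase B, n-BuOH, MTBE, 40 °C). By the empirical size rule for lipases on secondary alcohols, the (3R) acetate should react fast and be converted into (2S,3R)-5-(benzyloxy)-2-[3,4-bis(benzyloxy)phenyl]-3,7-dihydroxychromane-8-carbaldehyde F2. The (3S) acetate should stay acylated, is separated by chromatography and comes back to the route as 10.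

Step 14. C6 of ring A may be alkylated by the quinone methide, both in 12 (self-condensation) and in 19 (over-alkylation), which would lead to oligomerisation. The fallback blocks that carbon with a bromine cap, a device known from flavan-3-ol oligomer chemistry. It sets out from 11.
- Treatment with NBS (1.0 equiv, CH2Cl2, -20 °C) should brominate the only free ring-A carbon and give (2R,3S)-5-(benzyloxy)-2-[3,4-bis(benzyloxy)phenyl]-6-bromo-3,7-dihydroxychromane-8-carbaldehyde F3.
- NaBH4 reduction gives (2R,3S)-5-(benzyloxy)-2-[3,4-bis(benzyloxy)phenyl]-6-bromo-8-(hydroxymethyl)chromane-3,7-diol F4.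
- Pyridinium p-toluenesulfonate in the presence of 17 takes this through (2R,3S)-5-(benzyloxy)-2-[3,4-bis(benzyloxy)phenyl]-6-bromo-3-hydroxy-8-methylidene-3,4-dihydro-2H-chromen-7(8H)-one F5. The coupled product is 1-[3-({(2R,3S)-5-(benzyloxy)-2-[3,4-bis(benzyloxy)phenyl]-6-bromo-3,7-dihydroxychroman-8-yl}methyl)-2,4-dihydroxy-6-methoxy-5-methylphenyl]-2-methylpropan-1-one F6.
- Hydrogenation (H2, 10% Pd/C, NaOAc, THF-MeOH) removes the bromine and the three benzyl groups together, and the fallback comes back to the route at 20.

Step 2. Three processes may erode the yield: double hydroxymethylation, condensation to methylene-bridged dimers, and slow boronate formation at the hydrogen-bonded phenol. The fallback replaces electrophilic formaldehyde chemistry by cross-coupling. It sets out from 2, which is mono-iodinated (NIS, 1.0 equiv, MeCN, 0 °C) to 4-(benzyloxy)-2,6-dihydroxy-3-iodobenzaldehyde F7. A Stille hydroxymethylation with (tributylstannyl)methanol (Pd(PPh3)4, dioxane, 80 °C) then delivers the CH2OH group directly, and the fallback comes back to the route at 4, bypassing 3.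

Further compounds
F1 | step 7 | (2S,3R)-3-acetoxy-5-(benzyloxy)-2-[3,4-bis(benzyloxy)phenyl]-7-hydroxychromane-8-carbaldehyde | O=Cc1c(O)cc(OCc2ccccc2)c2c1O[C@@H](c1ccc(OCc3ccccc3)c(OCc3ccccc3)c1)[C@H](OC(C)=O)C2
F2 | step 7 | (2S,3R)-5-(benzyloxy)-2-[3,4-bis(benzyloxy)phenyl]-3,7-dihydroxychromane-8-carbaldehyde | O=Cc1c(O)cc(OCc2ccccc2)c2c1O[C@@H](c1ccc(OCc3ccccc3)c(OCc3ccccc3)c1)[C@H](O)C2
F3 | step 14 | (2R,3S)-5-(benzyloxy)-2-[3,4-bis(benzyloxy)phenyl]-6-bromo-3,7-dihydroxychromane-8-carbaldehyde | O=Cc1c(O)c(Br)c(OCc2ccccc2)c2c1O[C@H](c1ccc(OCc3ccccc3)c(OCc3ccccc3)c1)[C@@H](O)C2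
F4 | step 14 | (2R,3S)-5-(benzyloxy)-2-[3,4-bis(benzyloxy)phenyl]-6-bromo-8-(hydroxymethyl)chromane-3,7-diol | OCc1c(O)c(Br)c(OCc2ccccc2)c2c1O[C@H](c1ccc(OCc3ccccc3)c(OCc3ccccc3)c1)[C@@H](O)C2
F5 | step 14 | (2R,3S)-5-(benzyloxy)-2-[3,4-bis(benzyloxy)phenyl]-6-bromo-3-hydroxy-8-methylidene-3,4-dihydro-2H-chromen-7(8H)-one | C=C1C(=O)C(Br)=C(OCc2ccccc2)C2=C1O[C@H](c1ccc(OCc3ccccc3)c(OCc3ccccc3)c1)[C@@H](O)C2
F6 | step 14 | 1-[3-({(2R,3S)-5-(benzyloxy)-2-[3,4-bis(benzyloxy)phenyl]-6-bromo-3,7-dihydroxychroman-8-yl}methyl)-2,4-dihydroxy-6-methoxy-5-methylphenyl]-2-methylpropan-1-one | COc1c(C)c(O)c(Cc2c(O)c(Br)c(OCc3ccccc3)c3c2O[C@H](c2ccc(OCc4ccccc4)c(OCc4ccccc4)c2)[C@@H](O)C3)c(O)c1C(=O)C(C)C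
F7 | step 2 | 4-(benzyloxy)-2,6-dihydroxy-3-iodobenzaldehyde | O=Cc1c(O)cc(OCc2ccccc2)c(I)c1O
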